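## Retrosynthetic overview

1. Rings: A azepine, B pyrrole, C cyclohexane, D fused α-methyl-γ-lactone, E pendant α-methyl-γ-lactone on the pyrrole α-carbon. The two ring D stereocentres and the ring E methyl stereocentre are taken back to C=C bonds and set last by hydrogenation.
2. Key disconnection: the ring E bond between the lactone carbonyl carbon and its methyl-bearing α-carbon. The carbonyl carbon is CO, stitched between the carbinol oxygen and a terminal alkyne by alkoxycarbonyl-palladation and 5-exo-dig insertion (a [4+1] carbonylative annulation in which the carbonate-type carbon reacts as a metal-bound acyl donor, with reversed polarity).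
3. Enabling feature: the ring E oxygen sits on the carbinol carbon bonded to the pyrrole α-carbon of ring B, two carbons away from the α-carbon, so the O-bound CO reaches that carbon through a five-membered transition state. At that stage the pyrrole is conjugated to the ring D butenolide, which damps azafulvenium ionisation of the carbinol.
4. Ring E is grafted late onto the bare A–D skeleton: C–H formylation at the only free pyrrole α-position, then reagent-controlled allenylboration. Ring D comes from an intramolecular Horner–Wadsworth–Emmons reaction on the ring C ketone.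
5. Rings A and B form together from an amino dione and chloroacetaldehyde (nitrogen-triggered double condensation); ring C comes from a catalytic asymmetric Michael addition and Claisen cyclisation. Order of ring formation: C, then A + B, then D, then E.

Key step: step 11

Locants: rings B/C are numbered as an indole (N-1, C-2, C-3, C-3a, C-4 to C-7, C-7a) whose N-1 and C-7 are joined by the (CH2)4 bridge of ring A ("1,7-butano"). Ring D is fused at C-4/C-5 (lactone O on C-5; its methyl-bearing carbon is C-α). Ring E is a 5-oxooxolan-2-yl group on C-2.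

Assumption: the facial sense of the three catalyst- or reagent-controlled steps (1, 10, 12) is taken from the parent reactions; if a model reaction shows the opposite sense, the pseudoenantiomeric catalyst or antipodal reagent is used and the route is otherwise unchanged.

## Route

Step 1
Reactants: 1 dimethyl malonate; 2 (3E)-hex-3-en-2-one
Product: 3 dimethyl 2-[(3S)-5-oxohexan-3-yl]propanedioate
Conditions: 9-amino-9-deoxy-epi-quinidine (10 mol %), PhCO2H (20 mol %), THF, 25 °C
Reagents that add atoms: none
Why: Iminium activation of the enone by the primary amine of the cinchona catalyst, with the quinuclidine nitrogen guiding the malonate, should give the asymmetric Michael adduct, the catalyst shielding one enone face and so setting the (S) centre that becomes the ethyl-bearing C-6.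

Step 2
Reactants: 3 dimethyl 2-[(3S)-5-oxohexan-3-yl]propanedioate; 4 tert-butyl N-(4-bromobutyl)carbamate
Product: 5 dimethyl 2-{4-[(tert-butoxycarbonyl)amino]butyl}-2-[(3S)-5-oxohexan-3-yl]propanedioate
Conditions: NaH (1.05 equiv), NaI (10 mol %), DMF, 0 → 50 °C
Reagents that add atoms: none
Why: The malonate C–H is by far the most acidic site, so its sodium salt should undergo SN2 C-alkylation (malonic ester alkylation) with the primary bromide without touching the existing stereocentre.

Step 3
Reactants: 5 dimethyl 2-{4-[(tert-butoxycarbonyl)amino]butyl}-2-[(3S)-5-oxohexan-3-yl]propanedioate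
Product: 6 methyl (6S)-1-{4-[(tert-butoxycarbonyl)amino]butyl}-6-ethyl-2,4-dioxocyclohexane-1-carboxylate (mixture of C-1 epimers)
Conditions: LiN(SiMe3)2 (3.3 equiv), THF, −78 → 0 °C; then 1 M HCl
Reagents that add atoms: none
Why: Kinetic deprotonation of the methyl ketone at its CH3 group followed by intramolecular Claisen (Dieckmann-type, 6-exo-trig) condensation onto one of the two ester groups should close ring C; the low temperature disfavours retro-Michael cleavage, and the new quaternary centre is destroyed in step 4.

Step 4
Reactants: 6 methyl (6S)-1-{4-[(tert-butoxycarbonyl)amino]butyl}-6-ethyl-2,4-dioxocyclohexane-1-carboxylate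
Product: 7 (4R,5S)-4-(4-aminobutyl)-5-ethylcyclohexane-1,3-dione hydrochloride
Conditions: 6 M HCl, 100 °C
Reagents that add atoms: hydrogen chloride, Cl
Why: Acidic ester hydrolysis, β-keto acid decarboxylation and carbamate cleavage occur in one operation, and C-4 is protonated under equilibrating (enol) conditions, which should place the aminobutyl chain trans (diequatorial) to the ethyl group.

Step 5
Reactants: 7 (4R,5S)-4-(4-aminobutyl)-5-ethylcyclohexane-1,3-dione hydrochloride
Product: 9 (6S,7R)-6-ethyl-1,7-butano-1,5,6,7-tetrahydro-4H-indol-4-one, via bicyclic enaminone 8 (not isolated)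
Conditions: NaHCO3 (3 equiv), EtOH–H2O, 78 °C; then ClCH2CHO (50% in H2O), 78 °C
Reagents that add atoms: chloroacetaldehyde, ClCC=O
Why: Once freed, the tethered amine condenses with the nearer dione carbonyl (seven-membered ring rather than a nine-membered alternative) to the vinylogous amide 8, whose α-carbon and N–H then react with the aldehyde and chloromethyl carbons of chloroacetaldehyde with loss of water (Hantzsch-type pyrrole synthesis on an enaminone), closing rings A and B in one flask and fixing C-7 trans to the ethyl group.

Step 6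
Reactants: 9 (6S,7R)-6-ethyl-1,7-butano-1,5,6,7-tetrahydro-4H-indol-4-one
Product: 10 (5S,6R,7R)-6-ethyl-5-hydroxy-1,7-butano-1,5,6,7-tetrahydro-4H-indol-4-one
Conditions: KN(SiMe3)2, THF, −78 °C; 2-(benzenesulfonyl)-3-phenyloxaziridine, −78 °C; AcOH
Reagents that add atoms: 2-(benzenesulfonyl)-3-phenyloxaziridine, O=S(=O)(c1ccccc1)N1OC1c1ccccc1
Why: Enolate α-hydroxylation with an N-sulfonyloxaziridine should deliver oxygen anti to the neighbouring ethyl group, giving the 5,6-trans α-ketol, which is also the thermodynamically preferred diequatorial epimer.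

Step 7
Reactants: 10 (5S,6R,7R)-6-ethyl-5-hydroxy-1,7-butano-1,5,6,7-tetrahydro-4H-indol-4-one; 11 2-(diethoxyphosphoryl)propanoic acid
Product: 12 (5S,6R,7R)-6-ethyl-4-oxo-1,7-butano-4,5,6,7-tetrahydro-1H-indol-5-yl 2-(diethoxyphosphoryl)propanoate (epimers at the phosphorus-bearing carbon)
Conditions: DCC, DMAP (10 mol %), CH2Cl2, 0 → 25 °C
Reagents that add atoms: none
Why: Steglich esterification acylates the secondary α-ketol under neutral conditions that leave the pyrrole and the C-5 configuration untouched.

Step 8
Reactants: 12 (5S,6R,7R)-6-ethyl-4-oxo-1,7-butano-4,5,6,7-tetrahydro-1H-indol-5-yl 2-(diethoxyphosphoryl)propanoate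
Product: 13 tetracyclic butenolide: (5S,6R,7R)-6-ethyl-1,7-butano-indole core with ring D closed as an α-methylbutenolide (lactone O on C-5, C-4=C-α double bond, methyl on C-α)
Conditions: NaH (1.1 equiv), THF, 0 → 66 °C
Reagents that add atoms: none
Why: Intramolecular Horner–Wadsworth–Emmons olefination of the ring C ketone by the tethered phosphonate anion closes ring D as the butenolide; if C-5 epimerises through the furanolate, the isomer with the lactone oxygen trans to an equatorial ethyl group is the favoured one.

Step 9
Reactants: 13 tetracyclic butenolide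
Product: 15 2-formyl derivative of butenolide 13 (aldehyde on pyrrole C-2), via iminium dichlorophosphate 14 (not isolated)
Conditions: POCl3, DMF, ClCH2CH2Cl, 0 → 40 °C; then aq. NaOAc, 25 °C
Reagents that add atoms: N,N-dimethylformamide, CN(C)C=O; water, O
Why: Vilsmeier–Haack formylation is a C–H functionalisation that should go to the only free α-position of the pyrrole, which is also the position favoured by the vinylogous acyl substituent at C-3a.

Step 10
Reactants: 15 2-formyl derivative of butenolide 13
Product: 17 butenolide 13 bearing a (1R)-1-hydroxybut-3-yn-1-yl group on C-2, via diisopinocampheylborinate ester 16 (not isolated)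
Conditions: B-allenylbis(isopinocampheyl)borane [from (−)-α-pinene], Et2O, −78 → −20 °C; then HOCH2CH2NH2, 25 °C
Reagents that add atoms: B-allenylbis(isopinocampheyl)borane, C=C=CB([C@H]1C[C@H]2C[C@@H]([C@@H]1C)C2(C)C)[C@H]1C[C@H]2C[C@@H]([C@@H]1C)C2(C)C
Why: Asymmetric allenylboration (SE2′ transfer through a chair-like six-membered transition state) should add a propargyl group to the Re face of the aldehyde under reagent control, setting the (R) carbinol centre, and the non-acidic, non-oxidative work-up spares the pyrrolyl carbinol and the butenolide.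

Step 11
Reactants: 17 butenolide 13 bearing a (1R)-1-hydroxybut-3-yn-1-yl group on C-2
Product: 18 butenolide 13 bearing a (2R)-4-methylidene-5-oxooxolan-2-yl group on C-2
Conditions: PdI2 (2 mol %), PBu3 (4 mol %), CO (7 atm), MeCN, 75 °C
Reagents that add atoms: carbon monoxide, [C-]#[O+]
Why: The hydroxyl on the pyrrole-α carbinol carbon attacks CO on divalent palladium to give an alkoxycarbonyl–palladium iodide, which inserts the tethered terminal alkyne syn in a 5-exo-dig fashion; this insertion forms the bond between the new lactone carbonyl carbon and the future methyl-bearing α-carbon and thereby closes ring E, and protonolysis of the vinyl–palladium bond by the HI released in the first event returns PdI2. The closest known reaction type is the palladium-catalysed cyclocarbonylation of 3-butyn-1-ols to α-methylene-γ-butyrolactones, applied here to a heteroaryl carbinol. Ring E is closed by 5-exo-dig migratory insertion (carbon–carbon bond formation), the oxygen–carbonyl bond having been made first. No new stereocentre is created: the α-carbon emerges as an sp2 centre whose configuration is set in step 12, and the carbinol centre from step 10 is carried through because its C–O bond is never broken. The selectivity needed is chemoselectivity for carbonylation over oxygen-to-alkyne cycloisomerisation (a dihydrofuran) and over ionisation of the pyrrolyl carbinol to an azafulvenium ion. CO pressure with a basic phosphine favours the alkoxycarbonyl pathway, and the ring D butenolide, conjugated to the pyrrole as a vinylogous acyl group, lowers the electron density that would drive ionisation.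

Step 12
Reactants: 18 butenolide 13 bearing a (2R)-4-methylidene-5-oxooxolan-2-yl group on C-2
Product: 19 butenolide 13 bearing a (2R,4S)-4-methyl-5-oxooxolan-2-yl group on C-2
Conditions: Ru(OAc)2[(R)-BINAP] (2 mol %), H2 (100 atm), CH2Cl2, 50 °C
Reagents that add atoms: none
Why: Homogeneous asymmetric hydrogenation of an α-methylene-γ-butyrolactone with a BINAP–ruthenium diacetate catalyst is catalyst-controlled through chelation of the lactone carbonyl and should deliver hydrogen to the α-carbon on the face syn to the pyrrolyl group, giving the trans (2R,4S) lactone against the modest substrate preference for cis, while the tetrasubstituted ring D alkene is inert to this catalyst.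

Step 13
Reactants: 19 butenolide 13 bearing a (2R,4S)-4-methyl-5-oxooxolan-2-yl group on C-2
Product: 20 target CNP0232452.4: (4R,5S,6R,7R)-6-ethyl-1,7-butano-4,5,6,7-tetrahydroindole with the cis-fused (αR)-α-methyl-γ-lactone ring D across C-4/C-5 and a (2R,4S)-4-methyl-5-oxooxolan-2-yl group on C-2
Conditions: 10% Pd/C, H2 (20 atm), EtOAc, 25 °C
Reagents that add atoms: none
Why: Heterogeneous syn-hydrogenation of the tetrasubstituted, pyrrole-conjugated butenolide should take place on the face carrying the small allylic hydrogen at C-5 (anti to the C-6 ring carbon), delivering both new hydrogens cis to H-5 and so setting C-4 (R) and C-α (R) of the cis-fused ring D with the methyl group on the concave face.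

## Compound list

1 | dimethyl malonate | COC(=O)CC(=O)OC | starting material
2 | (3E)-hex-3-en-2-one | CC/C=C/C(C)=O | starting material
3 | dimethyl 2-[(3S)-5-oxohexan-3-yl]propanedioate | CC[C@H](C(C(=O)OC)C(=O)OC)CC(C)=O | intermediate
4 | tert-butyl N-(4-bromobutyl)carbamate | CC(C)(C)OC(=O)NCCCCBr | starting material
5 | dimethyl 2-{4-[(tert-butoxycarbonyl)amino]butyl}-2-[(3S)-5-oxohexan-3-yl]propanedioate | CC[C@H](C(CCCCNC(=O)OC(C)(C)C)(C(=O)OC)C(=O)OC)CC(C)=O | intermediate
6 | methyl (6S)-1-{4-[(tert-butoxycarbonyl)amino]butyl}-6-ethyl-2,4-dioxocyclohexane-1-carboxylate (C-1 epimers) | CC[C@H]1CC(=O)CC(=O)C1(CCCCNC(=O)OC(C)(C)C)C(=O)OC | intermediate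
7 | (4R,5S)-4-(4-aminobutyl)-5-ethylcyclohexane-1,3-dione hydrochloride | CC[C@H]1CC(=O)CC(=O)[C@@H]1CCCC[NH3+].[Cl-] | intermediate
8 | (5aR,6S)-6-ethyl-1,2,3,4,5,5a,6,7-octahydro-8H-1-benzazepin-8-one (bicyclic enaminone, not isolated) | CC[C@H]1CC(=O)C=C2NCCCC[C@H]12 | intermediate
9 | (6S,7R)-6-ethyl-1,7-butano-1,5,6,7-tetrahydro-4H-indol-4-one | CC[C@H]1CC(=O)c2ccn3c2[C@@H]1CCCC3 | intermediate
10 | (5S,6R,7R)-6-ethyl-5-hydroxy-1,7-butano-1,5,6,7-tetrahydro-4H-indol-4-one | CC[C@H]1[C@H](O)C(=O)c2ccn3c2[C@@H]1CCCC3 | intermediate
11 | 2-(diethoxyphosphoryl)propanoic acid | CCOP(=O)(OCC)C(C)C(=O)O | starting material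
12 | (5S,6R,7R)-6-ethyl-4-oxo-1,7-butano-4,5,6,7-tetrahydro-1H-indol-5-yl 2-(diethoxyphosphoryl)propanoate | CC[C@H]1[C@H](OC(=O)C(C)P(=O)(OCC)OCC)C(=O)c2ccn3c2[C@@H]1CCCC3 | intermediate
13 | tetracyclic butenolide (5S,6R,7R; ring D as α-methylbutenolide, O on C-5, C-4=C-α) | CC[C@H]1[C@@H]2OC(=O)C(C)=C2c2ccn3c2[C@@H]1CCCC3 | intermediate
14 | 2-(dimethyliminiomethyl) derivative of 13, dichlorophosphate salt (not isolated) | CC[C@H]1[C@@H]2OC(=O)C(C)=C2c2cc(C=[N+](C)C)n3c2[C@@H]1CCCC3.[O-]P(=O)(Cl)Cl | intermediate
15 | 2-formyl derivative of 13 | CC[C@H]1[C@@H]2OC(=O)C(C)=C2c2cc(C=O)n3c2[C@@H]1CCCC3 | intermediate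
16 | diisopinocampheylborinate ester of 17 (not isolated) | CC[C@H]1[C@@H]2OC(=O)C(C)=C2c2cc([C@@H](CC#C)OB([C@H]4C[C@H]5C[C@@H]([C@@H]4C)C5(C)C)[C@H]4C[C@H]5C[C@@H]([C@@H]4C)C5(C)C)n3c2[C@@H]1CCCC3 | intermediate
17 | 13 bearing (1R)-1-hydroxybut-3-yn-1-yl on C-2 | CC[C@H]1[C@@H]2OC(=O)C(C)=C2c2cc([C@H](O)CC#C)n3c2[C@@H]1CCCC3 | intermediate
18 | 13 bearing (2R)-4-methylidene-5-oxooxolan-2-yl on C-2 | CC[C@H]1[C@@H]2OC(=O)C(C)=C2c2cc([C@H]3CC(=C)C(=O)O3)n3c2[C@@H]1CCCC3 | intermediate
19 | 13 bearing (2R,4S)-4-methyl-5-oxooxolan-2-yl on C-2 | CC[C@H]1[C@@H]2OC(=O)C(C)=C2c2cc([C@H]3C[C@H](C)C(=O)O3)n3c2[C@@H]1CCCC3 | intermediate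
20 | CNP0232452.4 (4R,5S,6R,7R,αR; ring E 2R,4S) | CC[C@H]1[C@@H]2OC(=O)[C@H](C)[C@@H]2c2cc([C@H]3C[C@H](C)C(=O)O3)n3c2[C@@H]1CCCC3 | target

## Step count and risks

Total step count: 13. Longest linear sequence: 13 steps (from 1 and 2; 4 and 11 enter as single inputs).

Steps most likely to fail:

**Step 12.** The catalyst has to override the intrinsic preference for hydrogen delivery anti to the pyrrolyl group, so poor facial selectivity (cis lactone) is possible, as is migration of the exocyclic alkene into the ring before reduction. The fallback sets out from 15 and comes back at 19. It makes the cis lactone under substrate control in the carbinol-epimeric series and then inverts the carbinol centre: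
- 15 is treated with the antipodal allenylborane [from (+)-α-pinene], giving after ethanolamine cleavage of the diisopinocampheylborinate ester F1 the (1S)-homopropargylic alcohol F2.
- F2 is cyclocarbonylated under the conditions of step 11 to the (2S)-α-methylene lactone F3.
- Hydrogenation with RhCl(PPh3)3 and H2 (1 atm, benzene) should add hydrogen anti to the pyrrolyl group and give the cis-(2S,4S) lactone F4.
- LiOH (1 equiv, THF–H2O, 0 °C, then pH 5) opens the saturated lactone selectively to the (2S,4S)-4-hydroxy-2-methylbutanoic acid F5.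
- Mitsunobu lactonisation (PPh3, DIAD, THF, 0 °C) recloses the ring with inversion at the carbinol carbon to give 19.

**Step 13.** The tetrasubstituted, pyrrole-conjugated alkene may reduce sluggishly; once it is reduced, the electron-rich pyrrole makes the ring E pyrrolyl-carbinyl C–O bond prone to hydrogenolysis; and face selectivity may erode. The fallback sets out from 13 and comes back at 20, reducing ring D before ring E exists:
- 13 is hydrogenated (Pd/C, H2 50 atm, EtOAc; forcing conditions or NiCl2/NaBH4 are tolerable here) to the saturated tetracyclic lactone F6.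
- Vilsmeier–Haack formylation gives, via the iminium dichlorophosphate F7, the aldehyde F8.
- Allenylboration as in step 10 gives, via the borinate ester F9, the (1R)-homopropargylic alcohol F10.
- Cyclocarbonylation as in step 11 gives the (2R)-α-methylene lactone F11.
- Hydrogenation as in step 12 gives 20. The carbinol intermediates of this series sit on an electron-rich pyrrole and must be kept away from acid.

**Step 11.** Palladium may instead promote cycloisomerisation of the alkynol to a dihydrofuran or ionisation and elimination of the carbinol, or the catalyst may be deactivated. The fallback sets out from 17 and comes back at 18, forming the same bond by a radical instead of an organometallic pathway: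
- 17 is converted with COCl2 and pyridine (−40 °C) into the chloroformate F12.
- PhSeH and pyridine give the Se-phenyl selenocarbonate F13.
- Bu3SnH and AIBN (benzene, 80 °C, high dilution) generate the alkoxycarbonyl radical, which should cyclise 5-exo-dig onto the alkyne and, after hydrogen transfer to the vinyl radical, give 18. Loss of CO2 from the radical is the competing process to watch.

Further compounds
F1 | step 12 | diisopinocampheylborinate ester of F2 (not isolated) | CC[C@H]1[C@@H]2OC(=O)C(C)=C2c2cc([C@H](CC#C)OB([C@@H]4C[C@@H]5C[C@H]([C@H]4C)C5(C)C)[C@@H]4C[C@@H]5C[C@H]([C@H]4C)C5(C)C)n3c2[C@@H]1CCCC3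
F2 | step 12 | 13 bearing (1S)-1-hydroxybut-3-yn-1-yl on C-2 | CC[C@H]1[C@@H]2OC(=O)C(C)=C2c2cc([C@@H](O)CC#C)n3c2[C@@H]1CCCC3
F3 | step 12 | 13 bearing (2S)-4-methylidene-5-oxooxolan-2-yl on C-2 | CC[C@H]1[C@@H]2OC(=O)C(C)=C2c2cc([C@@H]3CC(=C)C(=O)O3)n3c2[C@@H]1CCCC3
F4 | step 12 | 13 bearing cis-(2S,4S)-4-methyl-5-oxooxolan-2-yl on C-2 | CC[C@H]1[C@@H]2OC(=O)C(C)=C2c2cc([C@@H]3C[C@H](C)C(=O)O3)n3c2[C@@H]1CCCC3
F5 | step 12 | (2S,4S)-4-hydroxy-2-methyl-4-(C-2 of 13)butanoic acid | CC[C@H]1[C@@H]2OC(=O)C(C)=C2c2cc([C@@H](O)C[C@H](C)C(=O)O)n3c2[C@@H]1CCCC3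
F6 | step 13 | saturated tetracyclic lactone (rings A–D of the target, C-2 unsubstituted) | CC[C@H]1[C@@H]2OC(=O)[C@H](C)[C@@H]2c2ccn3c2[C@@H]1CCCC3
F7 | step 13 | 2-(dimethyliminiomethyl) derivative of F6, dichlorophosphate salt (not isolated) | CC[C@H]1[C@@H]2OC(=O)[C@H](C)[C@@H]2c2cc(C=[N+](C)C)n3c2[C@@H]1CCCC3.[O-]P(=O)(Cl)Cl
F8 | step 13 | 2-formyl derivative of F6 | CC[C@H]1[C@@H]2OC(=O)[C@H](C)[C@@H]2c2cc(C=O)n3c2[C@@H]1CCCC3
F9 | step 13 | diisopinocampheylborinate ester of F10 (not isolated) | CC[C@H]1[C@@H]2OC(=O)[C@H](C)[C@@H]2c2cc([C@@H](CC#C)OB([C@H]4C[C@H]5C[C@@H]([C@@H]4C)C5(C)C)[C@H]4C[C@H]5C[C@@H]([C@@H]4C)C5(C)C)n3c2[C@@H]1CCCC3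
F10 | step 13 | F6 bearing (1R)-1-hydroxybut-3-yn-1-yl on C-2 | CC[C@H]1[C@@H]2OC(=O)[C@H](C)[C@@H]2c2cc([C@H](O)CC#C)n3c2[C@@H]1CCCC3
F11 | step 13 | F6 bearing (2R)-4-methylidene-5-oxooxolan-2-yl on C-2 | CC[C@H]1[C@@H]2OC(=O)[C@H](C)[C@@H]2c2cc([C@H]3CC(=C)C(=O)O3)n3c2[C@@H]1CCCC3
F12 | step 11 | chloroformate of 17 | CC[C@H]1[C@@H]2OC(=O)C(C)=C2c2cc([C@@H](CC#C)OC(Cl)=O)n3c2[C@@H]1CCCC3
F13 | step 11 | Se-phenyl selenocarbonate of 17 | CC[C@H]1[C@@H]2OC(=O)C(C)=C2c2cc([C@@H](CC#C)OC(=O)[Se]c4ccccc4)n3c2[C@@H]1CCCC3
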